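# Proposed total synthesis of CNP0130704.0 (31) by fourfold Dakin-type oxidation of a heptamer tetra-aldehyde

## The problem

Compound 31 is a linear chain of seven benzene rings, lettered A to G from the 2,4,6-trihydroxyphenoxy end, held together only by six diaryl ether oxygens. The ether bonds run from ring A carbon 1 to B1, B4 to C1, C6 to D1, D5 to E1, E6 to ring F carbon 1, and ring F carbon 4 to G1. There are eighteen free hydroxyls, no carbon–carbon bond between rings and no stereocentre, so the task is purely regiochemical: every oxygen on the right carbon, every ether between the right rings. Most ether carbons sit on electron-rich rings between two ortho substituents, the setting in which copper- or palladium-mediated ether couplings are least reliable. Rings C and E are pentaoxygenated with two neighbouring ether oxygens, and their C6 and E6 oxygens lie meta to every position that could carry an activating group. The free polyphenol, rich in phloroglucinol and pyrogallol units, is oxidised readily by air, above all in base, so the hydroxyls must stay masked until the last step. The enabling feature is that the hydroxyls at C4, D4, E4 and G4 each lie para to an ether carbon (C1, D1, E1, G1; D4 is also ortho to D5) and between two oxygenated carbons. A formyl group at these positions makes the para and ortho carbons open to fluoride displacement by phenoxides and is afterwards exchanged for hydroxyl by aryl migration to oxygen. The ether oxygens at B4 and at ring F carbon 4 have the same para relation to B1 and ring F carbon 1, so the same device can build rings B and F.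

## Retrosynthesis

**31 to 30.** The fourteen O–methyl bonds are cut last. Methyl ethers are preferred to benzyl ethers because they survive LiN(iPr)2, NaOMe and peracid, and BBr3 leaves diaryl ethers alone. The forward step must cleave all fourteen ethers and deliver the air-sensitive polyphenol without base.

**30 to 28 (key disconnection).** The four aryl C–O bonds at C4, D4, E4 and G4 are traced back to four formyl groups in tetra-aldehyde 28. Carrying these oxygens as methoxy groups from the start would leave C1, D1, D5, E1 and G1 without activation and force couplings between hindered, electron-rich partners. With formyl groups in place, every one of these ether bonds becomes a fluoride displacement. The forward reaction must achieve aryl migration at four sites in one operation and spare rings A, B and F.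

**28 to 27 to 16 + 26.** The methoxy groups at D3, E3 and E5 are exchanged for fluorides (27). The D5–O–E1 bond is then cut at E1, para to the ring E formyl group, giving tetramer phenol 16 and trimer dialdehyde 26. This cut is preferred to the C6–O–D1 cut because it divides the chain almost evenly and pairs the weakest nucleophile (a salicylaldehyde-type phenoxide) with the most electrophilic ring (a trifluorobenzaldehyde). After the union only ortho fluorides remain, so no oligomer can form. The forward step needs para selectivity on ring E.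

**16 to 14 to 13 + 2.** The D5 hydroxyl comes from one of the two equivalent ortho fluorides of 14 through a hydroxide equivalent. Cutting C6–O–D1 at D1 leads to trimer phenol 13 and 2,4,6-trifluorobenzaldehyde 2, whose para fluoride is the unhindered, most activated site.

**13 to 12 to 11 to 6 + 10, and 10 to 8 to 7.** The C6 oxygen is meta to the formyl group and cannot be introduced by displacement. It is therefore brought in with the ring, as 2,4,6-trifluorophenol 7 protected as its methoxymethyl ether 8. Lithiation between two fluorines and formylation give aldehyde 10, in which the formyl group is para to the fluoride that becomes C1. Dimer phenol 6 displaces that fluoride (11), NaOMe replaces the two ortho fluorides (12) and acid frees the C6 hydroxyl (13).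

**6 to 4 to 1 + 2.** Ring B is made from 2 as well: the phenoxide of 2,4,6-trimethoxyphenol 1 displaces the para fluoride, NaOMe installs the two methoxy groups (4), and the formyl group is converted into the B4 hydroxyl. Against an aryne or copper-mediated arylation of 1, this makes ring A carbon 1–O–B1 an activated displacement. It also tests the peracid step on the ring pattern present in 28.

**26 to 23 to 22 to 20 + 2, and 20 to 18 to 7 + 2.** Ring E enters as the nucleophile 7, whose oxygen becomes the E6 ether oxygen. Displacement on 2, methoxide exchange and formyl-to-hydroxyl conversion give phenol 20. A second round with 2 adds ring G and keeps its formyl group (22). The ring E formyl group is introduced last, by lithiation between two fluorines with the ring G aldehyde masked as acetal 23, so that 26 carries a para fluoride for the union with 16.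

## Roads not taken

**Alternative 1:** Here the carbon skeleton of ring E is cut. A squaric-acid-derived cyclobutenone A1, already bearing the ring F aryloxy group, three methoxy groups and a 1-methoxyvinyl group, is heated. It opens to a dienylketene, closes by six-electron electrocyclisation and tautomerises to the EFG phenol A2.
- Merits: all five oxygens of ring E are placed by construction, and the E1 hydroxyl emerges free for the next ether bond.
- Weak points: it solves one ring only. Ring C has the same pattern and would need the whole sequence again. None of the six ether bonds is helped, since the partners of A2 still need an activating group or a metal-mediated coupling.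
- Comparison: for the regiochemistry of ring E this road is safer than the chosen plan, which relies on para-selective fluoride displacement on 10 and 26. The chosen plan sets against this that one reaction type and two commercial fluoroarenes (2 and 7) serve all six ether bonds, with no separate ring synthesis.

**Alternative 2:** Here the two ether bonds and the methoxy group of ring D are cut. Aldehyde 2 acts as a linchpin: the fully methylated ABC phenol A3 takes the para fluoride, the EFG phenol A2 one ortho fluoride and NaOMe the last one, giving the mono-aldehyde heptamer A4.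
- Merits: it is the most convergent plan, and only one aldehyde has to be oxidised at the end, so its final oxidation is less demanding than the fourfold one chosen here.
- Weak points: the difficulty moves into the trimers. A3 and A2 contain no formyl group, so their four inner ether bonds and their pentaoxygenated rings must be made without activation. The ortho displacement by the bulky phenoxide of A2 on a ring already deactivated by one aryloxy group must also run cleanly in one pot.
- Comparison: the chosen plan uses the same ring D chemistry stepwise (steps 8, 9 and 15). It pays with three more aldehydes in the last oxidation and gains an activated displacement for every ether bond.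

**Alternative 3:** Here ring A is cut in the biomimetic sense. A triketide ester A5, attached through oxygen to ring B of a finished hexamer, is turned into a polyanion with excess LiN(iPr)2. Its terminal carbanion attacks the ester carbon, closing ring A as the phloroglucinol of A6.
- Merits: ring A is formed with its three hydroxyls free, and the hindered ether at ring A carbon 1 is never made by coupling.
- Weak points: ring A is the one ring that can be bought with the right oxygen pattern (1). The cyclisation must outrun the usual collapse of 3,5-dioxo esters to pyranones. The polyanion must form on a substrate with fifteen methyl ethers, and the hexamer, which is the real problem, is left untouched.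
- Comparison: it offers no gain in step count or certainty over the chosen plan, which needs one displacement on 2 for the same bond.

Key step: step 17

## Route

Remark: compounds 1, 2 and 7 are taken as catalogue chemicals; none of the compounds in the route has a stereocentre.

Step 1
Reactants: 1 2,4,6-trimethoxyphenol; 2 2,4,6-trifluorobenzaldehyde
Product: 4 2,6-dimethoxy-4-(2,4,6-trimethoxyphenoxy)benzaldehyde, via difluoro aldehyde 3 (not isolated)
Conditions: K2CO3, DMF, 0 °C to rt (N2); then NaOMe, MeOH, 60 °C
Reagents that add atoms: sodium methoxide, C[O-].[Na+]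
Why: Nucleophilic aromatic substitution; the hindered phenoxide should take the para fluoride, where the formyl group stays coplanar in the Meisenheimer adduct and the site is unshielded. NaOMe then replaces both ortho fluorides, each new methoxy group slowing further attack so that the aryloxy group is not exchanged.

Step 2
Reactants: 4 2,6-dimethoxy-4-(2,4,6-trimethoxyphenoxy)benzaldehyde
Product: 6 2,6-dimethoxy-4-(2,4,6-trimethoxyphenoxy)phenol, via aryl formate 5 (not isolated)
Conditions: mCPBA, NaHCO3, CH2Cl2, 0 °C to rt; aq. Na2S2O3; then K2CO3, MeOH, rt (N2)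
Reagents that add atoms: 3-chloroperoxybenzoic acid (mCPBA), OOC(=O)c1cccc(Cl)c1
Why: Dakin-type Baeyer–Villiger oxidation; the 2,6-dimethoxy-4-aryloxyphenyl group should migrate in preference to hydride, and the formate is methanolysed. The step also tests the tolerance of ring A towards the peracid before the key step.

Step 3
Reactants: 7 2,4,6-trifluorophenol
Product: 8 1,3,5-trifluoro-2-(methoxymethoxy)benzene
Conditions: MOMCl, K2CO3, acetone, 0 °C to rt
Reagents that add atoms: chloromethyl methyl ether, COCCl
Why: O-Alkylation of an acidic phenol; the methoxymethyl ether withstands the lithium amide, phenoxides and NaOMe of the next steps and is removed by acid without touching methyl ethers.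

Step 4
Reactants: 8 1,3,5-trifluoro-2-(methoxymethoxy)benzene
Product: 10 2,4,6-trifluoro-3-(methoxymethoxy)benzaldehyde, via aryllithium 9 (not isolated)
Conditions: LiN(iPr)2, THF, −78 °C; DMF, −78 to −20 °C; aq. NH4Cl
Reagents that add atoms: N,N-dimethylformamide, CN(C)C=O
Why: Directed ortho-metalation; the two equivalent C–H bonds flanked by two fluorines are by far the most acidic, and at −78 °C the ortho-fluoroaryllithium should not lose LiF. DMF delivers the formyl group para to the fluoride next to the protected oxygen.

Step 5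
Reactants: 6 2,6-dimethoxy-4-(2,4,6-trimethoxyphenoxy)phenol; 10 2,4,6-trifluoro-3-(methoxymethoxy)benzaldehyde
Product: 11 4-[2,6-dimethoxy-4-(2,4,6-trimethoxyphenoxy)phenoxy]-2,6-difluoro-3-(methoxymethoxy)benzaldehyde
Conditions: Cs2CO3, DMF, 0 °C to rt
Reagents that add atoms: none
Why: Nucleophilic aromatic substitution at the para fluoride; the bulky 2,6-dimethoxyphenoxide and the weakly coordinating caesium cation should disfavour the ortho sites next to the formyl group. The product is isolated so that any ortho isomer can be removed.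

Step 6
Reactants: 11 4-[2,6-dimethoxy-4-(2,4,6-trimethoxyphenoxy)phenoxy]-2,6-difluoro-3-(methoxymethoxy)benzaldehyde
Product: 12 4-[2,6-dimethoxy-4-(2,4,6-trimethoxyphenoxy)phenoxy]-2,6-dimethoxy-3-(methoxymethoxy)benzaldehyde
Conditions: NaOMe, MeOH–THF, 60 °C
Reagents that add atoms: sodium methoxide, C[O-].[Na+]
Why: Nucleophilic aromatic substitution of both fluorides ortho to the formyl group by the small methoxide ion; the methoxymethyl ether and the electron-rich para aryloxy group are stable to the base.

Step 7
Reactants: 12 4-[2,6-dimethoxy-4-(2,4,6-trimethoxyphenoxy)phenoxy]-2,6-dimethoxy-3-(methoxymethoxy)benzaldehyde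
Product: 13 4-[2,6-dimethoxy-4-(2,4,6-trimethoxyphenoxy)phenoxy]-3-hydroxy-2,6-dimethoxybenzaldehyde
Conditions: conc. HCl (cat.), MeOH–THF, 45 °C; aqueous work-up
Reagents that add atoms: none
Why: Acid-catalysed acetal exchange removes the methoxymethyl group as dimethoxymethane while aryl methyl ethers and diaryl ethers stay; any dimethyl acetal of the aldehyde reverts on aqueous work-up.

Step 8
Reactants: 13 4-[2,6-dimethoxy-4-(2,4,6-trimethoxyphenoxy)phenoxy]-3-hydroxy-2,6-dimethoxybenzaldehyde; 2 2,4,6-trifluorobenzaldehyde
Product: 14 3-(3,5-difluoro-4-formylphenoxy)-4-[2,6-dimethoxy-4-(2,4,6-trimethoxyphenoxy)phenoxy]-2,6-dimethoxybenzaldehyde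
Conditions: Cs2CO3, DMF, 0 °C to rt
Reagents that add atoms: none
Why: Nucleophilic aromatic substitution; the C6 phenoxide, flanked by a methoxy and an aryloxy group, should attack the unhindered para fluoride of 2. The product keeps only the less reactive ortho fluorides, so a second arylation is not expected.

Step 9
Reactants: 14 3-(3,5-difluoro-4-formylphenoxy)-4-[2,6-dimethoxy-4-(2,4,6-trimethoxyphenoxy)phenoxy]-2,6-dimethoxybenzaldehyde
Product: 16 3-(3-fluoro-4-formyl-5-hydroxyphenoxy)-4-[2,6-dimethoxy-4-(2,4,6-trimethoxyphenoxy)phenoxy]-2,6-dimethoxybenzaldehyde, via sulfonylethyl ether 15 (not isolated)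
Conditions: MeSO2CH2CH2OH (1.1 equiv), NaH (2.2 equiv), DMF, 0 °C to rt; aq. NH4Cl
Reagents that add atoms: 2-(methylsulfonyl)ethanol, CS(=O)(=O)CCO
Why: The alkoxide displaces one of the two equivalent ortho fluorides, and E1cB loss of methyl vinyl sulfone then unveils the phenoxide (hydroxide-equivalent substitution). The phenoxide deactivates ring D, so the second fluoride should stay.

Step 10
Reactants: 7 2,4,6-trifluorophenol; 2 2,4,6-trifluorobenzaldehyde
Product: 18 2,6-dimethoxy-4-(2,4,6-trifluorophenoxy)benzaldehyde, via pentafluoro ether 17 (not isolated)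
Conditions: K2CO3, DMF, rt; then NaOMe, MeOH, 50 °C
Reagents that add atoms: sodium methoxide, C[O-].[Na+]
Why: Nucleophilic aromatic substitution at the para fluoride of 2 by the weakly nucleophilic trifluorophenoxide, then exchange of the two formyl-activated ortho fluorides. The fluorines of the phenoxy ring have no activating group and should remain.

Step 11
Reactants: 18 2,6-dimethoxy-4-(2,4,6-trifluorophenoxy)benzaldehyde
Product: 20 2,6-dimethoxy-4-(2,4,6-trifluorophenoxy)phenol, via aryl formate 19 (not isolated)
Conditions: mCPBA, NaHCO3, CH2Cl2, 0 °C to rt; aq. Na2S2O3; then K2CO3, MeOH, rt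
Reagents that add atoms: 3-chloroperoxybenzoic acid (mCPBA), OOC(=O)c1cccc(Cl)c1
Why: Dakin-type Baeyer–Villiger oxidation as in step 2; the 2,6-dimethoxyaryl group migrates and the formate is methanolysed to the phenol that will carry ring G.

Step 12
Reactants: 20 2,6-dimethoxy-4-(2,4,6-trifluorophenoxy)phenol; 2 2,4,6-trifluorobenzaldehyde
Product: 22 4-[2,6-dimethoxy-4-(2,4,6-trifluorophenoxy)phenoxy]-2,6-dimethoxybenzaldehyde, via difluoro aldehyde 21 (not isolated)
Conditions: K2CO3, DMF, 0 °C to rt; then NaOMe, MeOH, 60 °C
Reagents that add atoms: sodium methoxide, C[O-].[Na+]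
Why: The same para-selective substitution and double methoxide exchange as in step 1, now building ring G on the hindered phenoxide of 20.

Step 13
Reactants: 22 4-[2,6-dimethoxy-4-(2,4,6-trifluorophenoxy)phenoxy]-2,6-dimethoxybenzaldehyde
Product: 23 2-[4-(dimethoxymethyl)-3,5-dimethoxyphenoxy]-1,3-dimethoxy-5-(2,4,6-trifluorophenoxy)benzene
Conditions: HC(OMe)3, MeOH, TsOH (cat.), rt; Et3N
Reagents that add atoms: trimethyl orthoformate, COC(OC)OC; methanol, CO
Why: Acid-catalysed acetalisation driven by the orthoformate; the acetal hides the ring G aldehyde from the lithium amide and the aryllithium of the next step.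

Step 14
Reactants: 23 2-[4-(dimethoxymethyl)-3,5-dimethoxyphenoxy]-1,3-dimethoxy-5-(2,4,6-trifluorophenoxy)benzene
Product: 26 3-[4-(4-formyl-3,5-dimethoxyphenoxy)-3,5-dimethoxyphenoxy]-2,4,6-trifluorobenzaldehyde, via aryllithium 24 (not isolated), via acetal aldehyde 25 (not isolated)
Conditions: LiN(iPr)2 (1.1 equiv), THF, −78 °C; DMF; then 1 M HCl, THF, rt
Reagents that add atoms: N,N-dimethylformamide, CN(C)C=O; water, O
Why: Directed ortho-metalation at one of the two equivalent ring E positions between two fluorines, far more acidic than any C–H next to methoxy or aryloxy groups, followed by formylation. The acidic work-up hydrolyses the electron-rich dimethyl acetal.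

Step 15
Reactants: 16 3-(3-fluoro-4-formyl-5-hydroxyphenoxy)-4-[2,6-dimethoxy-4-(2,4,6-trimethoxyphenoxy)phenoxy]-2,6-dimethoxybenzaldehyde; 26 3-[4-(4-formyl-3,5-dimethoxyphenoxy)-3,5-dimethoxyphenoxy]-2,4,6-trifluorobenzaldehyde
Product: 27 heptamer tetra-aldehyde trifluoride (as 28, with fluorine in place of methoxy at D3, E3 and E5)
Conditions: Cs2CO3, DMF, rt to 40 °C
Reagents that add atoms: none
Why: Nucleophilic aromatic substitution; the D5 phenoxide should take the E1 fluoride, the only one para to a formyl group, where attack leaves the carbonyl coplanar. Its own ring D is deactivated as a phenoxide and the product holds only ortho fluorides, so the union should stop at the heptamer.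

Step 16
Reactants: 27 heptamer tetra-aldehyde trifluoride
Product: 28 heptamer tetra-aldehyde (formyl groups at C4, D4, E4 and G4; fourteen methyl ethers)
Conditions: NaOMe, MeOH–THF, 50 °C
Reagents that add atoms: sodium methoxide, C[O-].[Na+]
Why: Threefold nucleophilic aromatic substitution of formyl-activated ortho fluorides. The fluorine-bearing carbons are far more electrophilic than the aryloxy-bearing ones, so exchange should outrun ether cleavage, and each new methoxy group deactivates its ring further.

Step 17
Reactants: 28 heptamer tetra-aldehyde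
Product: 30 heptamer tetraphenol (free hydroxyls at C4, D4, E4 and G4; fourteen methyl ethers), via tetraformate 29 (not isolated)
Conditions: mCPBA, NaHCO3, CH2Cl2, 0 °C to rt; aq. Na2S2O3; then K2CO3, MeOH (degassed), 0 °C
Reagents that add atoms: 3-chloroperoxybenzoic acid (mCPBA), OOC(=O)c1cccc(Cl)c1
Why: Each formyl carbon adds the peracid to give a peroxyhemiacetal (Criegee adduct), and the aryl group then migrates from carbon to the proximal peroxide oxygen as 3-chlorobenzoate leaves, which creates the four aryl carbon–oxygen bonds at C4, D4, E4 and G4 and gives tetraformate 29. The closest known reaction is the Dakin-type Baeyer–Villiger oxidation of 2,6-dialkoxybenzaldehydes to aryl formates, and methanolysis with K2CO3 then frees the phenols of 30. No ring is closed and no stereocentre is formed. Aryl migration must beat hydride migration at all four sites: every formyl-bearing ring has two ortho oxygen substituents and a para aryloxy group, which stabilise the electron-poor migrating carbon, and the same pattern is tested in steps 2 and 11. The peracid must also spare the electron-rich rings A, B and F: the NaHCO3 buffer and 0 °C keep acid-promoted ring hydroxylation slow, and the new oxygens stay protected as formates until the excess oxidant has been reduced with Na2S2O3. The methanolysis is run cold and degassed because the liberated 2,6-dioxygenated 4-aryloxyphenols are sensitive to air in base.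

Step 18
Reactants: 30 heptamer tetraphenol
Product: 31 CNP0130704.0, the heptamer with eighteen free hydroxyls
Conditions: BBr3 (excess), CH2Cl2, −78 °C to rt; MeOH, 0 °C (argon)
Reagents that add atoms: none
Why: Lewis-acid ether cleavage; bromide attacks the methyl group of each boron-complexed aryl methyl ether, while the six diaryl ethers have no alkyl carbon to attack and persist. Acidic, oxygen-free work-up protects the polyphenol.

## Compound list

1 | 2,4,6-trimethoxyphenol | COc1cc(OC)c(O)c(OC)c1 | starting material
2 | 2,4,6-trifluorobenzaldehyde | O=Cc1c(F)cc(F)cc1F | starting material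
3 | 2,6-difluoro-4-(2,4,6-trimethoxyphenoxy)benzaldehyde (formed in the flask, step 1) | COc1cc(OC)c(Oc2cc(F)c(C=O)c(F)c2)c(OC)c1 | intermediate
4 | 2,6-dimethoxy-4-(2,4,6-trimethoxyphenoxy)benzaldehyde | COc1cc(OC)c(Oc2cc(OC)c(C=O)c(OC)c2)c(OC)c1 | intermediate
5 | 2,6-dimethoxy-4-(2,4,6-trimethoxyphenoxy)phenyl formate (formed in the flask, step 2) | COc1cc(OC)c(Oc2cc(OC)c(OC=O)c(OC)c2)c(OC)c1 | intermediate
6 | 2,6-dimethoxy-4-(2,4,6-trimethoxyphenoxy)phenol | COc1cc(OC)c(Oc2cc(OC)c(O)c(OC)c2)c(OC)c1 | intermediate
7 | 2,4,6-trifluorophenol | Oc1c(F)cc(F)cc1F | starting material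
8 | 1,3,5-trifluoro-2-(methoxymethoxy)benzene | COCOc1c(F)cc(F)cc1F | intermediate
9 | [2,4,6-trifluoro-3-(methoxymethoxy)phenyl]lithium (formed in the flask, step 4) | COCOc1c(F)cc(F)c([Li])c1F | intermediate
10 | 2,4,6-trifluoro-3-(methoxymethoxy)benzaldehyde | COCOc1c(F)cc(F)c(C=O)c1F | intermediate
11 | 4-[2,6-dimethoxy-4-(2,4,6-trimethoxyphenoxy)phenoxy]-2,6-difluoro-3-(methoxymethoxy)benzaldehyde | COc1cc(OC)c(Oc2cc(OC)c(Oc3cc(F)c(C=O)c(F)c3OCOC)c(OC)c2)c(OC)c1 | intermediate
12 | 4-[2,6-dimethoxy-4-(2,4,6-trimethoxyphenoxy)phenoxy]-2,6-dimethoxy-3-(methoxymethoxy)benzaldehyde | COc1cc(OC)c(Oc2cc(OC)c(Oc3cc(OC)c(C=O)c(OC)c3OCOC)c(OC)c2)c(OC)c1 | intermediate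
13 | 4-[2,6-dimethoxy-4-(2,4,6-trimethoxyphenoxy)phenoxy]-3-hydroxy-2,6-dimethoxybenzaldehyde | COc1cc(OC)c(Oc2cc(OC)c(Oc3cc(OC)c(C=O)c(OC)c3O)c(OC)c2)c(OC)c1 | intermediate
14 | 3-(3,5-difluoro-4-formylphenoxy)-4-[2,6-dimethoxy-4-(2,4,6-trimethoxyphenoxy)phenoxy]-2,6-dimethoxybenzaldehyde | COc1cc(OC)c(Oc2cc(OC)c(Oc3cc(OC)c(C=O)c(OC)c3Oc3cc(F)c(C=O)c(F)c3)c(OC)c2)c(OC)c1 | intermediate
15 | 3-{3-fluoro-4-formyl-5-[2-(methylsulfonyl)ethoxy]phenoxy}-4-[2,6-dimethoxy-4-(2,4,6-trimethoxyphenoxy)phenoxy]-2,6-dimethoxybenzaldehyde (formed in the flask, step 9) | COc1cc(OC)c(Oc2cc(OC)c(Oc3cc(OC)c(C=O)c(OC)c3Oc3cc(F)c(C=O)c(OCCS(C)(=O)=O)c3)c(OC)c2)c(OC)c1 | intermediate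
16 | 3-(3-fluoro-4-formyl-5-hydroxyphenoxy)-4-[2,6-dimethoxy-4-(2,4,6-trimethoxyphenoxy)phenoxy]-2,6-dimethoxybenzaldehyde | COc1cc(OC)c(Oc2cc(OC)c(Oc3cc(OC)c(C=O)c(OC)c3Oc3cc(F)c(C=O)c(O)c3)c(OC)c2)c(OC)c1 | intermediate
17 | 2,6-difluoro-4-(2,4,6-trifluorophenoxy)benzaldehyde (formed in the flask, step 10) | O=Cc1c(F)cc(Oc2c(F)cc(F)cc2F)cc1F | intermediate
18 | 2,6-dimethoxy-4-(2,4,6-trifluorophenoxy)benzaldehyde | O=Cc1c(OC)cc(Oc2c(F)cc(F)cc2F)cc1OC | intermediate
19 | 2,6-dimethoxy-4-(2,4,6-trifluorophenoxy)phenyl formate (formed in the flask, step 11) | O=COc1c(OC)cc(Oc2c(F)cc(F)cc2F)cc1OC | intermediate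
20 | 2,6-dimethoxy-4-(2,4,6-trifluorophenoxy)phenol | Oc1c(OC)cc(Oc2c(F)cc(F)cc2F)cc1OC | intermediate
21 | 4-[2,6-dimethoxy-4-(2,4,6-trifluorophenoxy)phenoxy]-2,6-difluorobenzaldehyde (formed in the flask, step 12) | O=Cc1c(F)cc(Oc2c(OC)cc(Oc3c(F)cc(F)cc3F)cc2OC)cc1F | intermediate
22 | 4-[2,6-dimethoxy-4-(2,4,6-trifluorophenoxy)phenoxy]-2,6-dimethoxybenzaldehyde | O=Cc1c(OC)cc(Oc2c(OC)cc(Oc3c(F)cc(F)cc3F)cc2OC)cc1OC | intermediate
23 | 2-[4-(dimethoxymethyl)-3,5-dimethoxyphenoxy]-1,3-dimethoxy-5-(2,4,6-trifluorophenoxy)benzene | COC(OC)c1c(OC)cc(Oc2c(OC)cc(Oc3c(F)cc(F)cc3F)cc2OC)cc1OC | intermediate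
24 | aryllithium of 23, lithium on the ring E carbon between two fluorines (formed in the flask, step 14) | COC(OC)c1c(OC)cc(Oc2c(OC)cc(Oc3c(F)cc(F)c([Li])c3F)cc2OC)cc1OC | intermediate
25 | 3-{4-[4-(dimethoxymethyl)-3,5-dimethoxyphenoxy]-3,5-dimethoxyphenoxy}-2,4,6-trifluorobenzaldehyde (formed in the flask, step 14) | COC(OC)c1c(OC)cc(Oc2c(OC)cc(Oc3c(F)cc(F)c(C=O)c3F)cc2OC)cc1OC | intermediate
26 | 3-[4-(4-formyl-3,5-dimethoxyphenoxy)-3,5-dimethoxyphenoxy]-2,4,6-trifluorobenzaldehyde | O=Cc1c(OC)cc(Oc2c(OC)cc(Oc3c(F)cc(F)c(C=O)c3F)cc2OC)cc1OC | intermediate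
27 | heptamer tetra-aldehyde trifluoride (formyl at C4, D4, E4, G4; fluorine at D3, E3, E5; eleven methyl ethers) | COc1cc(OC)c(Oc2cc(OC)c(Oc3cc(OC)c(C=O)c(OC)c3Oc3cc(F)c(C=O)c(Oc4cc(F)c(C=O)c(F)c4Oc4cc(OC)c(Oc5cc(OC)c(C=O)c(OC)c5)c(OC)c4)c3)c(OC)c2)c(OC)c1 | intermediate
28 | heptamer tetra-aldehyde (formyl at C4, D4, E4, G4; fourteen methyl ethers) | COc1cc(OC)c(Oc2cc(OC)c(Oc3cc(OC)c(C=O)c(OC)c3Oc3cc(OC)c(C=O)c(Oc4cc(OC)c(C=O)c(OC)c4Oc4cc(OC)c(Oc5cc(OC)c(C=O)c(OC)c5)c(OC)c4)c3)c(OC)c2)c(OC)c1 | intermediate
29 | heptamer tetraformate (formyloxy at C4, D4, E4, G4; fourteen methyl ethers; formed in the flask, step 17) | COc1cc(OC)c(Oc2cc(OC)c(Oc3cc(OC)c(OC=O)c(OC)c3Oc3cc(OC)c(OC=O)c(Oc4cc(OC)c(OC=O)c(OC)c4Oc4cc(OC)c(Oc5cc(OC)c(OC=O)c(OC)c5)c(OC)c4)c3)c(OC)c2)c(OC)c1 | intermediate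
30 | heptamer tetraphenol (hydroxyl at C4, D4, E4, G4; fourteen methyl ethers) | COc1cc(OC)c(Oc2cc(OC)c(Oc3cc(OC)c(O)c(OC)c3Oc3cc(OC)c(O)c(Oc4cc(OC)c(O)c(OC)c4Oc4cc(OC)c(Oc5cc(OC)c(O)c(OC)c5)c(OC)c4)c3)c(OC)c2)c(OC)c1 | intermediate
31 | CNP0130704.0, heptamer with eighteen free hydroxyls | Oc1cc(O)c(Oc2cc(O)c(Oc3cc(O)c(O)c(O)c3Oc3cc(O)c(O)c(Oc4cc(O)c(O)c(O)c4Oc4cc(O)c(Oc5cc(O)c(O)c(O)c5)c(O)c4)c3)c(O)c2)c(O)c1 | target

## Step count and risks

Total: 18 steps. Longest linear sequence: 11 steps (steps 1, 2, 5, 6, 7, 8, 9, 15, 16, 17, 18).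

**Step 17 (key step).**
- What may go wrong: hydride instead of aryl migration at one of the four sites, or oxidative degradation of the electron-rich rings. The most likely failure is loss of the freed 4-aryloxyphenols to air or residual oxidant during the basic methanolysis.
- Fallback: the route is left at tetraformate 29, which is isolated after the reductive quench and treated directly with BBr3. The methanolic quench cleaves the formates together with the fourteen methyl ethers. The route is rejoined at 31, and the base-sensitive tetraphenol 30 is never formed. No new compound is made.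

**Step 15.**
- What may go wrong: competing attack at the ortho fluoride E3, and a slow union because both partners are large and E1 lies next to the ring F aryloxy group.
- Fallback: the bond order is inverted, setting out from 26 and 13 and returning at 27. The small phenoxide of purchased 2,4-difluoro-6-hydroxybenzaldehyde (O=Cc1c(O)cc(F)cc1F) is added slowly to a slight excess of 26 (Cs2CO3, DMF). This should give 2,6-difluoro-4-(3,5-difluoro-2-formylphenoxy)-3-[4-(4-formyl-3,5-dimethoxyphenoxy)-3,5-dimethoxyphenoxy]benzaldehyde F6, where isomers can be separated on a smaller molecule. The phenoxide of 13 then takes the only para fluoride of F6 (on ring D, flanked by two hydrogens) to give 27.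

**Step 5.**
- What may go wrong: erosion of para selectivity, because the para fluoride of 10 lies next to the methoxymethoxy group while one ortho fluoride is unhindered.
- Fallback: the ether is made by copper catalysis instead of fluoride displacement, setting out from 6 and returning at 12.
  - Purchased 2-bromo-4,6-difluorophenol (Oc1c(F)cc(F)cc1Br) is protected with MOMCl and K2CO3 to 1-bromo-3,5-difluoro-2-(methoxymethoxy)benzene F1.
  - Lithiation with LiN(iPr)2 at −78 °C between the two fluorines and formylation with DMF give 4-bromo-2,6-difluoro-3-(methoxymethoxy)benzaldehyde F2.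
  - NaOMe replaces the two ortho fluorides and leaves the para bromide, giving 4-bromo-2,6-dimethoxy-3-(methoxymethoxy)benzaldehyde F3.
  - Ullmann coupling of F3 with 6 (CuI, picolinic acid, K3PO4, DMSO, 90 °C) gives 12 with the regiochemistry fixed by the bromide.

**Step 16.**
- What may go wrong: cleavage of the doubly activated D5–O–E1 ether by methoxide attack at E1 or D5, or incomplete exchange of the hindered E5 fluoride.
- Fallback: the ring D methoxy group is installed before the union, setting out from 14 and returning at 28. Ring D then carries no fluoride when methoxide meets the heptamer, and only two exchanges remain.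
  - One equivalent of NaOMe converts 14 into 3-(3-fluoro-4-formyl-5-methoxyphenoxy)-4-[2,6-dimethoxy-4-(2,4,6-trimethoxyphenoxy)phenoxy]-2,6-dimethoxybenzaldehyde F7.
  - The hydroxide-equivalent protocol of step 9 gives, through 3-{4-formyl-3-methoxy-5-[2-(methylsulfonyl)ethoxy]phenoxy}-4-[2,6-dimethoxy-4-(2,4,6-trimethoxyphenoxy)phenoxy]-2,6-dimethoxybenzaldehyde F8, the phenol 3-(4-formyl-3-hydroxy-5-methoxyphenoxy)-4-[2,6-dimethoxy-4-(2,4,6-trimethoxyphenoxy)phenoxy]-2,6-dimethoxybenzaldehyde F9.
  - Union of F9 with 26 (Cs2CO3, DMF) gives the heptamer tetra-aldehyde with fluorine only at E3 and E5, F10.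
  - NaOMe converts F10 into 28.

**Step 9.**
- What may go wrong: addition of the alkoxide or of the sulfonyl-stabilised carbanion to the two aldehydes, or a second fluoride displacement before the elimination.
- Fallback: the D5 oxygen is brought in with ring D, setting out from 13 and returning at 16.
  - Purchased 2,4-difluoro-6-hydroxybenzaldehyde is protected (MOMCl, K2CO3) as 2,4-difluoro-6-(methoxymethoxy)benzaldehyde F4.
  - The phenoxide of 13 displaces its para fluoride (Cs2CO3, DMF) to give 3-[3-fluoro-4-formyl-5-(methoxymethoxy)phenoxy]-4-[2,6-dimethoxy-4-(2,4,6-trimethoxyphenoxy)phenoxy]-2,6-dimethoxybenzaldehyde F5.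
  - HCl in MeOH–THF frees 16.

**Step 18.**
- What may go wrong: incomplete cleavage leaving partly methylated material, and air oxidation of the polyphenol during isolation.
- Fallback: the crude product is isolated through a stable derivative, setting out from crude 31 and returning at 31. Acetylation with Ac2O and pyridine gives the octadeca-acetate F11, which can be chromatographed in air and separated from under-demethylated material. Deacetylation with degassed methanolic HCl at 40 °C returns 31 without base.

## Further compounds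

F0 | step 17 | none | none
F1 | step 5 | 1-bromo-3,5-difluoro-2-(methoxymethoxy)benzene | COCOc1c(F)cc(F)cc1Br
F2 | step 5 | 4-bromo-2,6-difluoro-3-(methoxymethoxy)benzaldehyde | COCOc1c(Br)cc(F)c(C=O)c1F
F3 | step 5 | 4-bromo-2,6-dimethoxy-3-(methoxymethoxy)benzaldehyde | COCOc1c(Br)cc(OC)c(C=O)c1OC
F4 | step 9 | 2,4-difluoro-6-(methoxymethoxy)benzaldehyde | COCOc1cc(F)cc(F)c1C=O
F5 | step 9 | 3-[3-fluoro-4-formyl-5-(methoxymethoxy)phenoxy]-4-[2,6-dimethoxy-4-(2,4,6-trimethoxyphenoxy)phenoxy]-2,6-dimethoxybenzaldehyde | COc1cc(OC)c(Oc2cc(OC)c(Oc3cc(OC)c(C=O)c(OC)c3Oc3cc(F)c(C=O)c(OCOC)c3)c(OC)c2)c(OC)c1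
F6 | step 15 | 2,6-difluoro-4-(3,5-difluoro-2-formylphenoxy)-3-[4-(4-formyl-3,5-dimethoxyphenoxy)-3,5-dimethoxyphenoxy]benzaldehyde | O=Cc1c(F)cc(F)cc1Oc1cc(F)c(C=O)c(F)c1Oc1cc(OC)c(Oc2cc(OC)c(C=O)c(OC)c2)c(OC)c1
F7 | step 16 | 3-(3-fluoro-4-formyl-5-methoxyphenoxy)-4-[2,6-dimethoxy-4-(2,4,6-trimethoxyphenoxy)phenoxy]-2,6-dimethoxybenzaldehyde | COc1cc(OC)c(Oc2cc(OC)c(Oc3cc(OC)c(C=O)c(OC)c3Oc3cc(F)c(C=O)c(OC)c3)c(OC)c2)c(OC)c1
F8 | step 16 | 3-{4-formyl-3-methoxy-5-[2-(methylsulfonyl)ethoxy]phenoxy}-4-[2,6-dimethoxy-4-(2,4,6-trimethoxyphenoxy)phenoxy]-2,6-dimethoxybenzaldehyde | COc1cc(OC)c(Oc2cc(OC)c(Oc3cc(OC)c(C=O)c(OC)c3Oc3cc(OC)c(C=O)c(OCCS(C)(=O)=O)c3)c(OC)c2)c(OC)c1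
F9 | step 16 | 3-(4-formyl-3-hydroxy-5-methoxyphenoxy)-4-[2,6-dimethoxy-4-(2,4,6-trimethoxyphenoxy)phenoxy]-2,6-dimethoxybenzaldehyde | COc1cc(OC)c(Oc2cc(OC)c(Oc3cc(OC)c(C=O)c(OC)c3Oc3cc(O)c(C=O)c(OC)c3)c(OC)c2)c(OC)c1
F10 | step 16 | heptamer tetra-aldehyde with fluorine at E3 and E5 and twelve methyl ethers | COc1cc(OC)c(Oc2cc(OC)c(Oc3cc(OC)c(C=O)c(OC)c3Oc3cc(OC)c(C=O)c(Oc4cc(F)c(C=O)c(F)c4Oc4cc(OC)c(Oc5cc(OC)c(C=O)c(OC)c5)c(OC)c4)c3)c(OC)c2)c(OC)c1
F11 | step 18 | octadeca-acetate of 31 | CC(=O)Oc1cc(OC(C)=O)c(Oc2cc(OC(C)=O)c(Oc3cc(OC(C)=O)c(OC(C)=O)c(OC(C)=O)c3Oc3cc(OC(C)=O)c(OC(C)=O)c(Oc4cc(OC(C)=O)c(OC(C)=O)c(OC(C)=O)c4Oc4cc(OC(C)=O)c(Oc5cc(OC(C)=O)c(OC(C)=O)c(OC(C)=O)c5)c(OC(C)=O)c4)c3)c(OC(C)=O)c2)c(OC(C)=O)c1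
A1 | alternative 1 | 2-[3,5-dimethoxy-4-(3,4,5-trimethoxyphenoxy)phenoxy]-3,4-dimethoxy-4-(1-methoxyethenyl)cyclobut-2-en-1-one (racemic) | C=C(OC)C1(OC)C(OC)=C(Oc2cc(OC)c(Oc3cc(OC)c(OC)c(OC)c3)c(OC)c2)C1=O
A2 | alternative 1 | 2-[3,5-dimethoxy-4-(3,4,5-trimethoxyphenoxy)phenoxy]-3,4,5-trimethoxyphenol (EFG phenol) | Oc1cc(OC)c(OC)c(OC)c1Oc1cc(OC)c(Oc2cc(OC)c(OC)c(OC)c2)c(OC)c1
A3 | alternative 2 | 6-[2,6-dimethoxy-4-(2,4,6-trimethoxyphenoxy)phenoxy]-2,3,4-trimethoxyphenol (ABC phenol) | COc1cc(OC)c(Oc2cc(OC)c(Oc3cc(OC)c(OC)c(OC)c3O)c(OC)c2)c(OC)c1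
A4 | alternative 2 | heptamer with a formyl group at D4 and seventeen methyl ethers | COc1cc(OC)c(Oc2cc(OC)c(Oc3cc(OC)c(OC)c(OC)c3Oc3cc(OC)c(C=O)c(Oc4cc(OC)c(OC)c(OC)c4Oc4cc(OC)c(Oc5cc(OC)c(OC)c(OC)c5)c(OC)c4)c3)c(OC)c2)c(OC)c1
A5 | alternative 3 | methyl 3,5-dioxo-6-aryloxyhexanoate, aryl being ring B of the fully methylated hexamer BCDEFG | COC(=O)CC(=O)CC(=O)COc1cc(OC)c(Oc2cc(OC)c(OC)c(OC)c2Oc2cc(OC)c(OC)c(Oc3cc(OC)c(OC)c(OC)c3Oc3cc(OC)c(Oc4cc(OC)c(OC)c(OC)c4)c(OC)c3)c2)c(OC)c1
A6 | alternative 3 | heptamer with free ring A hydroxyls and fifteen methyl ethers | Oc1cc(O)c(Oc2cc(OC)c(Oc3cc(OC)c(OC)c(OC)c3Oc3cc(OC)c(OC)c(Oc4cc(OC)c(OC)c(OC)c4Oc4cc(OC)c(Oc5cc(OC)c(OC)c(OC)c5)c(OC)c4)c3)c(OC)c2)c(O)c1
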